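1. Read this flask at 15 h. The maple run is this same flask, followed so far; birch is the earlier run with more reagent.

common to all: substrate 0.020 M
- maple: reagent 0.020 M (fed, over 20 min); the very flask that is asked about, followed so far; the fed solution adds 0.10 times the starting volume
- birch: reagent 0.040 M (fed, over 20 min); run made earlier; the fed solution adds 0.10 times the starting volume
- flask: reagent 0.0200 M (fed, over 20 min); the fed solution adds 0.10 times the starting volume; time 15 h

| run | time / h | substrate / % | first product / % |
|---|---|---|---|
| maple | 0.500 | 6.6 | 70.5 |
| maple | 0.667 | 7.0 | 70.4 |
| maple | 1.00 | 9.2 | 73.0 |
| maple | 1.50 | 8.8 | 71.4 |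
| maple | 2.50 | 8.0 | 71.6 |
| maple | 4.00 | 9.7 | 74.2 |
| maple | 6.00 | 8.7 | 71.2 |
| birch | 0.333 | 0 | 63.9 |
| birch | 1.00 | 0.9 | 27.1 |
| birch | 1.50 | 0 | 18.4 |
| birch | 2.50 | 1.8 | 11.1 |
| birch | 4.00 | 0 | 7.2 |
| birch | 5.00 | 0 | 6.5 |
| birch | 6.00 | 0 | 4.3 |

(each reading ± 1 percentage point)

* why nothing more happens at 15 h, or that something still does (the reagent has run out first / all of the substrate has reacted / forward and back rates have come level / it is still moving)
* conversion of substrate at 15 h
* amount of first product at 15 h, in percent of the substrate charged

- amounts are per litre of the starting volume; all of the dose is in the solution fed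
- the reaction counts as stopped when no species that holds the substrate changes by six tenths of a point or more over the second half of the time
- what has gone from substrate into another species counts as reacted, even if it can come back

2. Expect a still flask. Maple's first product read 70.5% at 0.500 h and 71.2% at 6.00 h, with a scatter of 1 percentage point. Its mean is 71.8%. Substrate's mean is 8.29%, so I reckon a conversion of 91.7%.

3. Add no reagent. In birch, at 2.00 equivalents, first product fell from 63.9% at 0.333 h to 4.3% at 6.00 h, and substrate read 0% at that last reading. So first product takes reagent too. I take reagent as the limiting reagent in maple.

4. Carry one count. If no reagent stands free, each point of first product has used one reagent, and each point that took a second has used two. Take the equivalents, 1.00 in maple, subtract first product and divide by two: 14.1%. This is the second-addition share, the part of the substrate charge holding two reagents.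

5. The forecast says the reagent has run out first, conversion 91.7%, first product 71.8%: “the readings are flat within scatter”.

6. The flask gives the reagent has run out first, conversion 90.3%, first product 72.6%.

    reagent + first product → bis adduct + released group (k = 0.0532 M⁻¹ s⁻¹)
    substrate + reagent → first product + released group (k = 0.663 M⁻¹ s⁻¹)
    substrate ⇌ dormant form (K = 0.420, k = 3.32 × 10⁻⁴ s⁻¹)

At 0.186 h in the flask, the step on substrate used reagent at 13 times the rate of the step on first product. Reagent ended at 0% of its charge, so the count on the flask's first product gives a share of 13.7%, with bis adduct standing at 13.7%. In the neighbour at 1.70 equiv, reagent also ended at 0%; the count on its first product, 29.5%, gives 70.2%, and its bis adduct stands at 70.2%.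

The data are calculated on assumed constants, and the scatter is random.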